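(The rate constants stand for no real mixture; the flask was simulated.)

The constant of chain growth stood at 1.63 × 10⁶ times that of self-condensation, yet I expected self-condensation to take a visible share of this flask's free monomer.

    2 free monomer → self-condensation product (k1 = 0.173 M⁻¹ s⁻¹)
    2 growing radical → dead chain (k2 = 4.8 × 10⁷ M⁻¹ s⁻¹)
    initiator → 2 initiating radical (k3 = 0.0845 s⁻¹)
    free monomer + growing radical → monomer in chains + growing radical, rate k4*[growing radical]*[free monomer] (k4 = 2.82 × 10⁵ M⁻¹ s⁻¹)
    free monomer + initiating radical → growing radical + monomer in chains (k5 = 2.26 × 10⁵ M⁻¹ s⁻¹)

free monomer 0.59 M; initiator 2.3 mM; time 4.0 min

- which holds at 4.0 min: what has brought the reaction to rest, or that it has not come to rest (forward and back rates have come level / it is still moving / all of the free monomer has reacted)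
- how much monomer in chains there is at 4.0 min, in percent of the free monomer charged

- a species is counted by the free monomer in it: one self-condensation product counts as two
- a doubled species enters its step squared and goes two at a time
- the reaction counts as stopped when no species that holds the free monomer changes by six tenths of a point or more over the second half of the time
- run time (flask): 4.0 min

The two constants multiply different things. I took growing radical as made as fast as it dies, which put [growing radical] at the root of the initiator constant times the initiator charge over the pairing constant: 2.01 × 10⁻⁶ M, far below the 0.59 M of free monomer. So a free monomer joined chains at a pseudo-first-order 0.567 s⁻¹, and went to self-condensation at 0.204 s⁻¹ at the charge. Their ratio, 0.360, is the condensation ratio s: self-condensation's rate per free monomer at the charge over chain growth's rate.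

Both steps run one way, and the half-life of free monomer by chain growth, 1.22 s, was shorter than the initiator's 8.20 s, so I held [growing radical] level while free monomer lasted and committed to a flask whose free monomer had reacted out by 4.0 min. As free monomer fell, self-condensation's rate per monomer fell with it, so the chains' share over the run, ln(1 + s)/s, came to 85.4 %, more than the 73.5 % of the first moment.

The forecast gave all of the free monomer has reacted and 85 %, since self-condensation “falls off with the square of the monomer concentration”. The simulation gave all of the free monomer has reacted, with 85.0 % in chains at 4.00 min.

In this flask half of the self-condensation turnover was done by 0.532 s and half of the chain turnover by 1.11 s, twice as late, and at 4.00 min 15.0 % stood as self-condensation product beside 0 % of free monomer. For the neighbour flask with 0.24 M of free monomer and the same initiator, I reckoned s at 0.146, which gives 93.3 %, and that flask read 93.1 % in chains.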